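Percentages of J turn into concentrations on multiplying by the charge of G, so we start there.

| flask | G | L | temperature | remark | time |
|---|---|---|---|---|---|
| gamma | 0.026 M | 1 equiv | 45 °C | run made earlier |  |
| zeta | 0.051 M | 1 equiv | 56 °C | run made earlier |  |
| blue | 0.080 M | 1.00 equiv | 50 °C |  | 5.0 min |
| amber | 0.050 M | 1.00 equiv | 50 °C |  | 5.0 min |

| run | time / min | J / % | D / % |
|---|---|---|---|
| gamma | 0.250 | 9.4 | 0 |
| gamma | 0.500 | 17.6 | 0.5 |
| gamma | 1.00 | 29.1 | 1.2 |
| gamma | 2.00 | 41.7 | 2.5 |
| gamma | 4.00 | 51.3 | 3.2 |
| zeta | 0.250 | 33.1 | 0.9 |
| zeta | 0.500 | 45.4 | 1.7 |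
| zeta | 1.00 | 56.7 | 2.4 |
| zeta | 2.00 | 62.1 | 3.4 |
| zeta | 4.00 | 65.0 | 5.7 |

(standard deviation of a reading: 0.5 percentage points)

- the winner by share of J in all that became J or D or Q; "neither" if no more than 2 percentage points parts them (blue / amber / neither)
- share of J in all that became J or D or Q, blue
- share of J in all that became J or D or Q, amber

- a reading or a percentage of J counts all its forms, free or not
- where the amount of G changes, what is given in equivalents or mol% on it follows

The highest [J] read so far is the last zeta reading, 33.1 mM, more than the last gamma reading of 13.3 mM. We call it [J]top, the top of the tested range of total J, and [J]top over a flask's charge of G is that flask's room. The room is 41.4% in blue and 66.3% in amber. Zeta's last yield in blue would mean 52.0 mM, more than [J]top, so on that yield blue leaves the tested range. Our reckoning gives no share, but it does make us doubt blue.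

The forecast says neither, with 68% (62% to 74%) for blue and 68% (63% to 73%) for amber: “I see no evidence of concentration dependence”. We differ in that doubt.

The flask gives blue, with 78.0% in blue and 74.0% in amber, each above the top of its forecast range.

    L + J → Q (k = 0.105 /M/s, Ea = 45.0 kJ/mol)
    X ⇌ J, rate k2*(cs2 - [J]) while solid is left; crystals form when [J] > cs2 (solubility = 29.0 mM, k = 0.103 /s)
    G + L → J (k = 0.426 /M/s, Ea = 70.0 kJ/mol)
    G → D (k = 4.77 × 10⁻⁴ /s, Ea = 91.0 kJ/mol)
    (constants at 50 °C)

In amber, with each step taken net and going into X counted as use, dissolved J was made 6.68 times as fast as it was used at 0.511 min, and 0.969 times as fast at 5.00 min, with 5.37% of its L left. Between those times the ratio crossed one. At 5.00 min blue's J, 67.1%, stood past its room and included 30.8% as crystals X, while amber's J, 61.1%, stood inside its room and included 3.02% as X.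

The neighbour of amber with 0.20 M of G has a room of 16.6%. At 5.00 min it gives J 76.4%, of which X is 61.8%, and a share of 84.5%.

(The readings were computed with made-up constants; the scatter is artificial.)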